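**Retrosynthetic overview**
1. Feature used: in ring B the 7β-isopropenyl group (C11–C13) sits next to the oxygenated pair C8/C9 and syn to H-10. H-10 and C12 are therefore the two ends of a retro-ene array H–C10–C9–C8···C11–C12.
2. Key disconnection: re-form C8–C11 and return H-10 to C12, so 13 (9-silyloxy-8,11-diene) ⇒ 12 (gem-dimethylcyclopropane with a 9-silyloxy-Δ9(10) bond, a 2-carene). In the forward direction a thermal homodienyl [1,5]-H shift cuts C8–C11, makes the isopropenyl group, sets C10 (cis-decalin) and moves the enol ether to C8=C9.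
3. After it: O8 by bromination and tiglate SN2 at C8, O9 by β-face reduction of the C9 ketone, then the second tiglate.
4. Before it: 12 ⇐ ene-dione 11 (CuH, hydride to C1) ⇐ enone 8 (γ-oxidation at C9) ⇐ Robinson annulation of 4-isocaranone with (E)-pent-3-en-2-one, anti to the CMe2 bridge (bonds C4–C5 and C1–C10, ring A).
5. Ring order: ring B with C7 and the masked isopropenyl group is bought as (+)-3-carene, ring A is closed in step 3, and the three-membered ring is opened in step 7.

Key step: step 7

Remark on the chemistry: every compound, the C10 ones included, carries eremophilane atom numbers (decalin C1–C10, C11–C13 side chain, C14 on C5, C15 on C4; β = face of C14). It is assumed that next to the C9 ketone the cis-fused C10 epimer is the stable one, because a trans-decalin would force the 7β side chain axial and syn to C14.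

**Step 1**
Reactants: 1 (+)-3-carene
Product: 3 4-isocaranol (C10-OH anti to the CMe2 bridge; C14 syn to it), via caran-4-ylborane 2 (not isolated)
Conditions: BH3·THF, THF, 0 °C to rt; then NaOH, H2O2, 0 °C
Reagents that add atoms: borane B (boron stays in 2 only); hydrogen peroxide OO
Why: Hydroboration–oxidation: borane adds syn to C5=C10 from the face anti to the CMe2 bridge with boron on the less substituted C10, and the oxidation retains configuration (both new centres are erased or reset in steps 2 and 3).

**Step 2**
Reactants: 3 4-isocaranol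
Product: 4 4-isocaranone (C10 ketone; C5-H/C14 next to it)
Conditions: DMP, CH2Cl2, rt
Reagents that add atoms: none
Why: Dess–Martin oxidation of a secondary alcohol under neutral conditions leaves the cyclopropane untouched.

**Step 3**
Reactants: 4 4-isocaranone; 5 (E)-pent-3-en-2-one
Product: 8 8,11-cycloeremophil-1(10)-en-2-one (4β,5β-dimethyl; cyclopropane C7–C8–C11 on the β face), via Michael diketone 6 (not isolated), via cis-ketol 7 (not isolated)
Conditions: KOH, EtOH, −10 °C to rt, then reflux
Reagents that add atoms: none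
Why: Robinson annulation: the more substituted C5 enolate of this 2-methylcyclohexanone-type ketone adds to the enone on the face anti to the CMe2 bridge (C5 set, C14 syn to the cyclopropane), the (E)-enone gives the cis-4,5-dimethyl relation known for 2-methylcyclohexanones (C4 set), and aldol condensation of C1 on C10 closes ring A.

**Step 4**
Reactants: 8 8,11-cycloeremophil-1(10)-en-2-one
Product: 10 9α-hydroxy-8,11-cycloeremophil-1(10)-en-2-one, via TBS dienol ether 9 (not isolated)
Conditions: TBSOTf, Et3N, CH2Cl2, 0 °C; then mCPBA, −20 °C; aqueous work-up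
Reagents that add atoms: tert-butyldimethylsilyl triflate CC(C)(C)[Si](C)(C)OS(=O)(=O)C(F)(F)F (silyl group in 9 only); mCPBA OOC(=O)c1cccc(Cl)c1
Why: Vinylogous Rubottom oxidation: soft enolisation gives the extended dienol silyl ether, whose C9=C10 bond is epoxidised anti to the CMe2 bridge and collapses to the γ-hydroxy enone as in the 6-hydroxylation of steroidal 4-en-3-ones, without a radical or cation at the cyclopropylcarbinyl C9.

**Step 5**
Reactants: 10 9α-hydroxy-8,11-cycloeremophil-1(10)-en-2-one
Product: 11 8,11-cycloeremophil-1(10)-ene-2,9-dione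
Conditions: DMP, CH2Cl2, rt
Reagents that add atoms: none
Why: Dess–Martin oxidation of the allylic, cyclopropyl-substituted carbinol proceeds without ionisation at C9, so the three-membered ring stays closed.

**Step 6**
Reactants: 11 8,11-cycloeremophil-1(10)-ene-2,9-dione
Product: 12 9-(dimethylphenylsilyloxy)-8,11-cycloeremophil-9-en-2-one (C9=C10 enol ether; free C2 ketone)
Conditions: [(Ph3P)CuH]6 (cat.), PhMe2SiH, PhMe, 0 °C to rt
Reagents that add atoms: dimethylphenylsilane C[SiH](C)c1ccccc1
Why: Copper hydride catalysed 1,4-hydrosilylation: hydride goes to the unsubstituted C1 (β to the C9 carbonyl) and not to the fully substituted C10, so the copper enolate of the C9 ketone is silylated and the C2 ketone is released.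

**Step 7**
Reactants: 12 9-(dimethylphenylsilyloxy)-8,11-cycloeremophil-9-en-2-one
Product: 13 9-(dimethylphenylsilyloxy)-10βH-eremophila-8,11-dien-2-one
Conditions: o-dichlorobenzene (dilute), BHT (cat.), base-washed sealed tube, 200 °C
Reagents that add atoms: none
Why: Concerted suprafacial homodienyl [1,5]-hydrogen shift (retro-ene): a hydrogen of the endo methyl group C12 on C11 moves to C10 while the C8–C11 cyclopropane bond breaks and the C11=C12 and C8=C9 π bonds form through a six-membered transition state. The closest known case is the thermal isomerisation of 2-carene, the same vinylcyclopropane with the same substitution at the accepting carbon, to trans-p-mentha-2,8-diene, and more generally of cis-1-methyl-2-vinylcyclopropanes to 1,4-dienes. No ring is closed; the three-membered ring is opened, and release of its strain makes the step irreversible. C10 is the only new stereocentre and is fixed by the transition-state geometry: the hydrogen comes from the methyl group lying over the β face, so H-10 ends syn to C11 and C14 (cis-decalin), while C4, C5 and C7 are untouched. The step needs cleavage of the external C8–C11 bond and not of C7–C8, which the bicycle secures because only the external bond is parallel to the enol ether π orbitals; only the isopropenyl isomer, never the isopropylidene one, can form because the hydrogen can only come from a methyl group. The enol ether ends at C8=C9, which makes C8 the next nucleophilic site.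

**Step 8**
Reactants: 13 9-(dimethylphenylsilyloxy)-10βH-eremophila-8,11-dien-2-one; 14 tiglic acid
Product: 16 8α-tigloyloxy-10βH-eremophil-11-ene-2,9-dione, via 8β-bromo diketone 15 (not isolated)
Conditions: NBS, THF, −78 °C; then 14, Cs2CO3, DMF, 0 °C to rt
Reagents that add atoms: N-bromosuccinimide BrN1C(=O)CCC1=O (bromine in 15 only)
Why: Electrophilic bromination of the silyl enol ether (far more nucleophilic than the isopropenyl group) occurs axially from the open β face, and SN2 displacement of the α-bromo ketone by caesium tiglate inverts C8 to the equatorial 8α-ester, which is also the thermodynamic epimer.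

**Step 9**
Reactants: 16 8α-tigloyloxy-10βH-eremophil-11-ene-2,9-dione
Product: 19 9α-hydroxy-8α-tigloyloxy-10βH-eremophil-11-en-2-one, via C2 dimethyl ketal 17 (not isolated), via ketal alcohol 18 (not isolated)
Conditions: CeCl3·7H2O (cat.), HC(OMe)3, MeOH, rt; NaBH4, −40 °C; then 1 M HCl, THF, 0 °C
Reagents that add atoms: trimethyl orthoformate COC(OC)OC (methoxy groups in 17 and 18 only); water O (carbonyl oxygen at C2 of 19)
Why: One-pot selective ketalisation and borohydride reduction (Luche-type): the unhindered C2 ketone is masked in situ as its dimethyl ketal while the C9 ketone between two branched carbons is not, borohydride attacks C9 from the β face because the axial C5–C4 bond blocks the α face (axial 9α-alcohol, cis to O8), and the acidic work-up returns the C2 ketone.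

**Step 10**
Reactants: 19 9α-hydroxy-8α-tigloyloxy-10βH-eremophil-11-en-2-one; 20 tigloyl chloride
Product: 21 8α,9α-bis(tigloyloxy)-10βH-eremophil-11-en-2-one (CNP0249036.2)
Conditions: pyridine, DMAP (cat.), CH2Cl2, 40 °C
Reagents that add atoms: none
Why: DMAP-catalysed acylation of the hindered axial 9α-alcohol with the acid chloride in pyridine (no trialkylamine, hence no vinylketene and no double-bond shift); a tigloyl shift between O8 and O9 in 19 would be harmless because both oxygens end as tiglates.

**Compound list**
1 | (+)-3-carene, (1S,6R)-3,7,7-trimethylbicyclo[4.1.0]hept-3-ene | CC1(C)[C@H]2CC(C)=CC[C@@H]12 | starting material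
2 | caran-4-ylborane (boron on C10, anti to CMe2) | CC1(C)[C@H]2C[C@@H](C)[C@H](B)C[C@@H]12 | intermediate
3 | 4-isocaranol | CC1(C)[C@H]2C[C@@H](C)[C@H](O)C[C@@H]12 | intermediate
4 | 4-isocaranone | CC1(C)[C@H]2C[C@@H](C)C(=O)C[C@@H]12 | intermediate
5 | (E)-pent-3-en-2-one | C/C=C/C(C)=O | starting material
6 | Michael diketone (C5 quaternary, 4-oxopentan-2-yl chain anti to CMe2) | CC1(C)[C@H]2C[C@](C)([C@@H](C)CC(C)=O)C(=O)C[C@@H]12 | intermediate
7 | cis-ketol (10β-hydroxy-8,11-cycloeremophilan-2-one) | CC1(C)[C@H]2C[C@@]3(C)[C@](O)(CC(=O)C[C@@H]3C)C[C@@H]12 | intermediate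
8 | 8,11-cycloeremophil-1(10)-en-2-one | CC1(C)[C@H]2C[C@@]3(C)C(=CC(=O)C[C@@H]3C)C[C@@H]12 | intermediate
9 | 2-(tert-butyldimethylsilyloxy)-8,11-cycloeremophila-1,9-diene | CC1(C)[C@H]2C[C@@]3(C)C(C=C(O[Si](C)(C)C(C)(C)C)C[C@@H]3C)=C[C@@H]12 | intermediate
10 | 9α-hydroxy-8,11-cycloeremophil-1(10)-en-2-one | CC1(C)[C@H]2C[C@@]3(C)C(=CC(=O)C[C@@H]3C)[C@H](O)[C@@H]12 | intermediate
11 | 8,11-cycloeremophil-1(10)-ene-2,9-dione | CC1(C)[C@H]2C[C@@]3(C)C(=CC(=O)C[C@@H]3C)C(=O)[C@@H]12 | intermediate
12 | 9-(dimethylphenylsilyloxy)-8,11-cycloeremophil-9-en-2-one | CC1(C)[C@H]2C[C@@]3(C)C(CC(=O)C[C@@H]3C)=C(O[Si](C)(C)c4ccccc4)[C@@H]12 | intermediate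
13 | 9-(dimethylphenylsilyloxy)-10βH-eremophila-8,11-dien-2-one | C=C(C)[C@H]1C[C@@]2(C)[C@H](CC(=O)C[C@@H]2C)C(O[Si](C)(C)c3ccccc3)=C1 | intermediate
14 | tiglic acid, (E)-2-methylbut-2-enoic acid | OC(=O)/C(C)=C/C | starting material
15 | 8β-bromo-10βH-eremophil-11-ene-2,9-dione | C=C(C)[C@H]1C[C@@]2(C)[C@H](CC(=O)C[C@@H]2C)C(=O)[C@H]1Br | intermediate
16 | 8α-tigloyloxy-10βH-eremophil-11-ene-2,9-dione | C=C(C)[C@H]1C[C@@]2(C)[C@H](CC(=O)C[C@@H]2C)C(=O)[C@@H]1OC(=O)/C(C)=C/C | intermediate
17 | 2,2-dimethoxy-8α-tigloyloxy-10βH-eremophil-11-en-9-one | C=C(C)[C@H]1C[C@@]2(C)[C@H](CC(OC)(OC)C[C@@H]2C)C(=O)[C@@H]1OC(=O)/C(C)=C/C | intermediate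
18 | 2,2-dimethoxy-8α-tigloyloxy-10βH-eremophil-11-en-9α-ol | C=C(C)[C@H]1C[C@@]2(C)[C@H](CC(OC)(OC)C[C@@H]2C)[C@H](O)[C@@H]1OC(=O)/C(C)=C/C | intermediate
19 | 9α-hydroxy-8α-tigloyloxy-10βH-eremophil-11-en-2-one | C=C(C)[C@H]1C[C@@]2(C)[C@H](CC(=O)C[C@@H]2C)[C@H](O)[C@@H]1OC(=O)/C(C)=C/C | intermediate
20 | tigloyl chloride, (E)-2-methylbut-2-enoyl chloride | ClC(=O)/C(C)=C/C | starting material
21 | 8α,9α-bis(tigloyloxy)-10βH-eremophil-11-en-2-one (CNP0249036.2) | C=C(C)[C@H]1C[C@@]2(C)[C@H](CC(=O)C[C@@H]2C)[C@H](OC(=O)/C(C)=C/C)[C@@H]1OC(=O)/C(C)=C/C | target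

Total step count: 10. Longest linear sequence: 10 steps (1 → 21).

**Steps most likely to fail**

Step 7. At the temperature needed, the silyl enol ether may lose or transfer its silyl group on the vessel wall. Crowding at the fully substituted C10 may also slow the hydrogen shift until decomposition competes.
- The fallback replaces the pericyclic opening by an ionic one and sets out from 12.
- Mild hydrolysis (AcOH, THF, H2O) should give the cyclopropyl diketone 8,11-cycloeremophilane-2,9-dione F1.
- Me3SiI in CH2Cl2 at −40 °C should open the ketone-activated C8–C11 bond by homoconjugate addition of iodide at C11, giving 11-iodo-9-(trimethylsilyloxy)-10βH-eremophil-8-en-2-one F2.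
- DBU should then remove HI to give 9-(trimethylsilyloxy)-10βH-eremophila-8,11-dien-2-one F3.
- F3 is brominated under the conditions of step 8 and comes back to the route at 15.
- In this variant C10 rests only on equilibration next to the C9 ketone.

Step 9. Ketalisation at C2 may stay incomplete, so that the C2 ketone is reduced as well. The small hydride may also show poor facial selectivity at C9.
- The fallback uses a discrete protecting group and a bulky hydride, and sets out from 16.
- Ethylene glycol with PPTS in refluxing benzene should give 2,2-ethylenedioxy-8α-tigloyloxy-10βH-eremophil-11-en-9-one F4.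
- L-Selectride in THF at −78 °C should give 2,2-ethylenedioxy-8α-tigloyloxy-10βH-eremophil-11-en-9α-ol F5.
- Acylation with 20 as in step 10 should give 2,2-ethylenedioxy-8α,9α-bis(tigloyloxy)-10βH-eremophil-11-ene F6.
- PPTS in wet acetone should then remove the dioxolane, and the fallback comes back to the route at 21.

Step 3. The Michael addition at the hindered C5 is slow and reversible. Reaction through the C9 enolate, polymerisation of 5 and loss of selectivity at C4 may therefore take over.
- The fallback fixes the regiochemistry in a preformed nucleophile and makes the C4–C5 bond under Lewis acid control. It sets out from 4.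
- Thermodynamic silylation (Me3SiCl, NaI, Et3N, MeCN) should give 4-(trimethylsilyloxy)car-3-ene F7.
- A Mukaiyama–Michael addition of F7 to 5 (TiCl4, CH2Cl2, −78 °C) comes back to the route at 6.
- Here 6 is isolated and then closed to 8 with KOH in MeOH.

**Further compounds**
F1 | step 7 | 8,11-cycloeremophilane-2,9-dione (10βH) | CC1(C)[C@H]2C[C@@]3(C)[C@H](CC(=O)C[C@@H]3C)C(=O)[C@@H]12
F2 | step 7 | 11-iodo-9-(trimethylsilyloxy)-10βH-eremophil-8-en-2-one | CC(C)(I)[C@H]1C[C@@]2(C)[C@H](CC(=O)C[C@@H]2C)C(O[Si](C)(C)C)=C1
F3 | step 7 | 9-(trimethylsilyloxy)-10βH-eremophila-8,11-dien-2-one | C=C(C)[C@H]1C[C@@]2(C)[C@H](CC(=O)C[C@@H]2C)C(O[Si](C)(C)C)=C1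
F4 | step 9 | 2,2-ethylenedioxy-8α-tigloyloxy-10βH-eremophil-11-en-9-one | C=C(C)[C@H]1C[C@@]2(C)[C@H](CC3(OCCO3)C[C@@H]2C)C(=O)[C@@H]1OC(=O)/C(C)=C/C
F5 | step 9 | 2,2-ethylenedioxy-8α-tigloyloxy-10βH-eremophil-11-en-9α-ol | C=C(C)[C@H]1C[C@@]2(C)[C@H](CC3(OCCO3)C[C@@H]2C)[C@H](O)[C@@H]1OC(=O)/C(C)=C/C
F6 | step 9 | 2,2-ethylenedioxy-8α,9α-bis(tigloyloxy)-10βH-eremophil-11-ene | C=C(C)[C@H]1C[C@@]2(C)[C@H](CC3(OCCO3)C[C@@H]2C)[C@H](OC(=O)/C(C)=C/C)[C@@H]1OC(=O)/C(C)=C/C
F7 | step 3 | 4-(trimethylsilyloxy)car-3-ene | CC1(C)[C@H]2CC(C)=C(O[Si](C)(C)C)C[C@@H]12
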